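At the reading of 3.3 min the south-east run has 62.7% of its charge left, and at 6.3 min it has 39.7%; the east run carries the same charge, so we ask how its left fraction falls from there to 19 min.

| flask | starting material | catalyst | time |
|---|---|---|---|
| south-east | 1.00 M | 0.0100 M |  |
| south | 0.500 M | 0.0100 M |  |
| north-west | 1.00 M | 0.0300 M |  |
| west | 3.00 M | 0.0100 M |  |
| east | 1.00 M | 0.0100 M | 19 min |

- south-east run (time / min: [target] / M): 0.25: 0.031; 0.48: 0.061; 0.91: 0.116; 1.7: 0.209; 3.3: 0.373; 6.3: 0.603
- south run (time / min: [target] / M): 0.25: 0.022; 0.48: 0.033; 0.91: 0.073; 1.7: 0.120; 3.3: 0.212; 6.3: 0.333
- north-west run (time / min: [target] / M): 0.25: 0.074; 0.48: 0.138; 0.91: 0.248; 1.7: 0.421; 3.3: 0.687; 6.3: 0.912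
- west run (time / min: [target] / M): 0.25: 0.066; 0.48: 0.130; 0.91: 0.240; 1.7: 0.443; 3.3: 0.812; 6.3: 1.411

(scatter of a reading: 0.003 M)

1. how the opening rate goes with [starting material] round the charge of the south-east run: the exponent of the rate at two percent of starting material gone to target (one fixed amount of target, the same in the runs compared)
2. how the opening rate goes with [catalyst] round the charge of the south-east run: the exponent of the rate at two percent of starting material gone to target
3. the south run starts with 0.500 M less of starting material than the south-east run, and with no target. Compared where both hold the same amount of starting material, once fifteen percent of what the south run was charged with has turned into target, is the south run faster, slower or alike (within a tenth)?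
4. target in the east run at 19 min, as a share of the starting material charged

- Overall: starting material -> target, with catalyst as catalyst.
- Constant volume, constant temperature.
- Bound and free are read together.
- An order is taken over about fifteen percent of the charge, up and down.

We call specific rate the share of what is still left that turns to target per minute, which is the constant a pseudo-first-order reading would give: the logarithm of the fall in the left fraction, divided by the time between. Over those two readings of the south-east run it is 0.152 min⁻¹. Held steady to 19 min, it leaves 5.74% of the charge, a first estimate of 94.3% converted.

The weak link is that steadiness, since from the start to 1.7 min the same run shows 0.138 min⁻¹, so the specific rate climbs as the left fraction falls. The south run can supply the lower stretch, if a flask holding a given amount behaves alike whatever its history. At 0.152 min⁻¹, we reckon the south-east run down to the south charge at 4.79 min. Adding the south run's 1.7 min to that time, we reckon 0.386 M left in the south-east run, and the south run reads 0.380 M.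

So the east run should reach the south run's last reading, 16.7% of the east charge, at 11.1 min. The south run's last stretch gives a specific rate of 0.182 min⁻¹, higher than before. Carried to 19 min, that leaves 3.97% in the east run, and we commit to 96.0% converted.

The forecast gives orders of 0.73 and 0.8, calls the comparison alike, since “No product effect or catalyst decay shows”, and puts the yield at 96%, level with ours.

    catalyst + starting material → target + catalyst (14.88 L mol⁻¹ min⁻¹)
    2 starting material ⇌ idle substrate dimer, settled at all times (0.6390 L mol⁻¹)
    starting material → target (0.07860 min⁻¹)

The east run gives 96.8%; the orders are 0.72 and 0.65, the second below the forecast's, and the south run is alike at a ratio of 1.0. In the south-east run the target comes to half of the charge at 4.81 min, where our reckoning at 0.152 min⁻¹ gave 4.79 min. Taking our reckoned 11.1 min for the east run's arrival at 16.7%, the 3.20% left at 19 min asks for an average specific rate of 0.209 min⁻¹ over that stretch, above the 0.182 min⁻¹ we carried.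

The data were generated by integration with constants of no real substance.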